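I start with an easy step: I read the flasks and take slopes by hand.

| setting | alpha | beta | theta |
|---|---|---|---|
| starting material | 0.250 M | 0.250 M | 0.250 M |
| reagent | 0.625 M | 0.310 M | 0.140 M |
| time |  |  | 10 min |

| alpha run: time / min | alpha run: [product] / M | beta run: time / min | beta run: [product] / M |
|---|---|---|---|
| 2.0 | 0.1048 | 2.0 | 0.0573 |
| 4.0 | 0.1590 | 4.0 | 0.0894 |
| 6.0 | 0.1878 | 6.0 | 0.1062 |
| 8.0 | 0.2115 | 8.0 | 0.1210 |
| 10 | 0.2229 | 10 | 0.1306 |

(scatter of a reading: 0.001 M)

1. apparent order in [reagent] of the starting rate, round the charge of the alpha run (the rate where two percent of its starting material have turned into product)
2. product in the theta run at 10 min, as a share of the starting material charged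

- Overall: starting material + reagent -> product.
- Constant volume, constant temperature.
- A reading of a species includes what of it is bound.
- "The second partner" is reagent.
- An order is taken over about fifteen percent of the charge, up and down.

In the beta run I divide each slope by the starting material left at mid-interval, assuming first order in each partner. Over the first 2.0 min that gives 0.129 /min. From 8.0 min to 10 min it gives 0.0386 /min. I assume this figure follows the free reagent. Its fall per unit of product is 0.934 /M/min. The straight line through both points reaches zero at 0.167 M of product, so I take that as my estimate of the level of the beta curve, which is lower than either charge of the beta run. I call the reagent charge divided by that level the reagent price, the reagent lost per product made: 1.85. It is a reading, and its last slope rests on two readings with their scatter.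

I now draw the theta curve. By the same price, the level of the theta run is 0.0755 M, which is less than its starting material, so I take reagent as the limiting reagent of the theta run. Its starting slope is 0.0176 M/min. The knee, where product reaches 0.0377 M, comes at 3.25 min. Integrating the same rate to 10 min gives 0.0645 M, or 25.8%. For the order, the first readings of the beta and alpha runs give 0.861, a reading averaged over 2.0 min and taken between the two reagent charges, not round the alpha charge.

The forecast gives an order of 0.9, from 0.7 to 1.05, and 28%, from 18% to 35%, saying “reagent-poor conditions should give about 0.07 M product”. My share is lower than its 28%.

The flask gives an order of 1.0 and 25.4%.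

    starting material + reagent ⇌ product + by-product (1.644 /M/min, 0.2742 /M/min)
    2 starting material ⇌ idle substrate dimer, settled at all times (17.00 /M)
    reagent + by-product ⇌ reagent-by-product salt, settled at all times (286.0 /M)

The power-law fit gives 24.6% for the theta run, and the fit with main steps alone gives 32.2%. At the price of 1.85, the theta product at 10 min has cost 0.118 M of the 0.140 M reagent charged. In the beta run, product reaches 0.125 M at 8.67 min, and by the same price that has cost 0.232 M of its 0.310 M reagent.

The readings are calculated with made-up constants; scatter was added.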